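**Retrosynthesis (ring-formation order: A → THF acetal → C → D → δ-lactone)**
1. Cleave C9–C10 and the lactone: a tertiary C10 radical (from a C10 tertiary alcohol) cyclizes 6-exo onto the C9=C11 enone of the bicycle. The C20 primary alcohol and C7 acid are first joined as an ester.
2. Ring C/D: a Pd(II) cycloalkenylation of a silyl dienol ether closes the bicyclo[3.2.1]octane. The C8 quaternary centre comes from an ene-reductase desymmetrization of a 4,4-disubstituted cyclohexadienone.
3. C15 is oxidized (SeO2, then DMP) to the 15-oxo-16-ene, and an ene-reductase delivers the 16-methyl group.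
4. Ring A and the C6 acetal: Cu-catalysed asymmetric conjugate addition sets C4. Orthoformate C-functionalization of the silyl enol ether, then intramolecular transacetalization, gives the cis-fused 2-methoxy-THF. The C10 ketone becomes the C10/C20 diol.

Assumptions: (i) the exo (convex-face) OMe anomer in the target is the thermodynamic one and equilibrates in step 5; (ii) an enzyme-panel hit with the needed enantiopreference exists for steps 13 and 25.

---

**Step 1**
Reactants: 1, 3-ethoxycyclohex-2-en-1-one
Product: 2, 3-(hydroxymethyl)cyclohex-2-en-1-one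
Conditions: Bu3SnCH2OCH(Me)OEt, n-BuLi, THF, −78 °C; add 1; then 2 M HCl, THF, 25 °C
Reagents that add atoms: tributyl[(1-ethoxyethoxy)methyl]stannane, CCCC[Sn](CCCC)(CCCC)COC(C)OCC (supplies CH2O)
Why: The α-alkoxy organolithium adds 1,2 to the vinylogous ester and acid hydrolysis performs the Stork–Danheiser transposition, which also cleaves the ethoxyethyl group.

**Step 2**
Reactants: 2
Product: 3, 3-[(tert-butyldimethylsilyloxy)methyl]cyclohex-2-en-1-one
Conditions: TBSCl, imidazole, DMF, 25 °C
Reagents that add atoms: TBSCl, CC(C)(C)[Si](C)(C)Cl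
Why: Standard silylation of the primary alcohol prepares a Grignard-compatible β-substituted enone.

**Step 3**
Reactants: 3
Product: 4, TMS enol ether of 3-methyl-3-(TBSOCH2)cyclohexanone, enol double bond C10=C5, C4 stereocentre as drawn
Conditions: MeMgBr, CuBr·SMe2 (5 mol%), Josiphos-type ligand (6 mol%; enantiomer chosen to give the C4 configuration shown), t-BuOMe, −78 °C; then TMSCl, DMPU, −78→0 °C (crude used directly)
Reagents that add atoms: MeMgBr, C[Mg]Br (C18 methyl); TMSCl, C[Si](C)(C)Cl
Why: Cu-catalysed asymmetric conjugate addition to the β-substituted enone builds the quaternary C4 centre (the first stereocentre). The magnesium enolate is trapped regiospecifically as the C10=C5 silyl enol ether.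

**Step 4**
Reactants: 4
Product: 5, 2-(dimethoxymethyl)-3-methyl-3-(TBSOCH2)cyclohexan-1-one (C5 epimeric mixture)
Conditions: HC(OMe)3, TMSOTf (5 mol%), CH2Cl2, −78→−30 °C
Reagents that add atoms: trimethyl orthoformate, COC(OC)OC (supplies CH(OMe)2, the C6 carbon)
Why: Noyori-type Mukaiyama addition of the silyl enol ether to the dimethoxycarbenium ion installs C6 at C5. C5 is epimerizable and is corrected in step 5.

**Step 5**
Reactants: 5
Product: 6, cis-fused 2-methoxytetrahydrofuran-cyclohexanone (C6 acetal, C10 ketone)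
Conditions: PPTS, MeOH, 45 °C; then PPTS, PhMe, 4 Å MS, 60 °C
Reagents that add atoms: none
Why: Methanolysis of the TBS ether frees C19–OH, which undergoes intramolecular transacetalization. Only the cis-fused THF can form, so enolization at C5 converges on the configuration required by C4, and the exo-OMe anomer is favoured.

**Step 6**
Reactants: 6
Product: 7, exocyclic C10=C20 methylene
Conditions: Cp2TiMe2, PhMe/THF, 70 °C, dark
Reagents that add atoms: Petasis reagent, C[Ti](C)(C1C=CC=C1)C1C=CC=C1 (supplies CH2)
Why: Petasis methylenation is non-basic, so it avoids E1cB opening of the β-alkoxy acetal that a phosphonium ylide could cause.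

**Step 7**
Reactants: 7
Product: 8, C10-hydroxy/C20-hydroxymethyl diol (C10 epimers)
Conditions: OsO4 (5 mol%), NMO, acetone/H2O, 25 °C
Reagents that add atoms: OsO4, O=[Os](=O)(=O)=O; NMO, C[N+]1([O-])CCOCC1 (source of the two oxygens)
Why: Upjohn syn-dihydroxylation of the 1,1-disubstituted alkene; the C10 configuration is irrelevant because C10 is later converted to a planar radical.

**Step 8**
Reactants: 9, 4-oxocyclohexane-1-carboxylic acid
Product: 10, tert-butyl 4-oxocyclohexane-1-carboxylate
Conditions: Boc2O, DMAP (cat.), t-BuOH, 40 °C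
Reagents that add atoms: t-BuOH, CC(C)(C)O; Boc2O, CC(C)(C)OC(=O)OC(=O)OC(C)(C)C (tert-butyl source)
Why: Boc2O/DMAP tert-butyl esterification gives an ester that is later cleaved without hydroxide, avoiding retro-Claisen of the C7/C15 β-dicarbonyl unit.

**Step 9**
Reactants: 10
Product: 11, tert-butyl 1,4-dioxaspiro[4.5]decane-8-carboxylate
Conditions: TMSOCH2CH2OTMS, TMSOTf (cat.), CH2Cl2, −78→0 °C
Reagents that add atoms: 1,2-bis(trimethylsilyloxy)ethane, C[Si](C)(C)OCCO[Si](C)(C)C (supplies OCH2CH2O)
Why: Noyori ketalization under non-protic conditions protects the C12 ketone and leaves the tert-butyl ester intact.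

**Step 10**
Reactants: 11
Product: 12, tert-butyl 8-allyl-1,4-dioxaspiro[4.5]decane-8-carboxylate
Conditions: LDA, THF, −78 °C; allyl bromide, −78→0 °C
Reagents that add atoms: allyl bromide, C=CCBr (supplies C15–C17)
Why: Ester-enolate alkylation builds the C8 quaternary centre, which is still prochiral because both ring arms are identical.

**Step 11**
Reactants: 12
Product: 13, tert-butyl 1-allyl-4-oxocyclohexane-1-carboxylate
Conditions: PPTS, acetone/H2O, 60 °C
Reagents that add atoms: water, O (ketone oxygen)
Why: Mild acid hydrolysis of the dioxolane, with the tert-butyl ester untouched.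

**Step 12**
Reactants: 13
Product: 14, tert-butyl 1-allyl-4-oxocyclohexa-2,5-diene-1-carboxylate
Conditions: IBX (3 equiv), DMSO/PhF, 85 °C
Reagents that add atoms: none
Why: Nicolaou IBX double dehydrogenation cannot aromatize because C4 is quaternary, so it gives the prochiral cross-conjugated dienone.

**Step 13**
Reactants: 14
Product: 15, tert-butyl (R)-1-allyl-4-oxocyclohex-2-ene-1-carboxylate
Conditions: ene-reductase (Old Yellow Enzyme family), NADP+ (cat.), glucose/GDH, KPi pH 7.0, 5% DMSO, 30 °C
Reagents that add atoms: none (adds H2 from NADPH/H2O)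
Why: The flavin-dependent ene-reductase (EC 1.3.1.31) reduces exactly one of the two enantiotopic enone C=C bonds by hydride delivery to Cβ, making C8 quaternary and stereogenic (desymmetrization).

**Step 14**
Reactants: 15
Product: 16, 2-silyloxy-1,3-diene (silyl dienol ether)
Conditions: LiHMDS, TMSCl, Et3N, THF, −78 °C
Reagents that add atoms: TMSCl, C[Si](C)(C)Cl
Why: Kinetic deprotonation can only occur at the α′ position (C13) because C8 is quaternary, giving a single regio-defined cross-conjugated enol ether.

**Step 15**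
Reactants: 16
Product: 17, tert-butyl 6-methylidene-4-oxobicyclo[3.2.1]oct-2-ene-1-carboxylate
Conditions: Pd(OAc)2 (1.0 equiv), MeCN, 25 °C
Reagents that add atoms: none
Why: Toyota-type Pd(II) cycloalkenylation: the enol ether carbon C13 attacks the Pd-bound allyl alkene at C16 (5-exo) and β-hydride elimination gives the exocyclic C16=C17. The bridged geometry fixes C13 relative to C8, and the enone C9=C11 is retained as the radical acceptor.

**Step 16**
Reactants: 17
Product: 18, the carboxylic acid (C7 acid)
Conditions: TMSOTf, 2,6-lutidine, CH2Cl2, 0 °C; then H2O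
Reagents that add atoms: none
Why: Non-protic tert-butyl ester cleavage avoids protonating the exocyclic alkene (Wagner–Meerwein risk) and avoids hydroxide.

**Step 17**
Reactants: 8 and 18
Product: 19, C20 ester of diol 8 (tertiary C10–OH free)
Conditions: 2,4,6-Cl3C6H2COCl, Et3N, THF, 25 °C; then 8, DMAP, PhMe, 25 °C
Reagents that add atoms: none (the trichlorobenzoyl group is lost)
Why: Yamaguchi esterification selectively acylates the unhindered primary C20 alcohol through a mixed anhydride, leaving the tertiary alcohol free.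

**Step 18**
Reactants: 19
Product: 20, tertiary N-phthalimidoyl oxalate
Conditions: (COCl)2, pyridine, CH2Cl2, 0 °C; then N-hydroxyphthalimide, Et3N, DMAP
Reagents that add atoms: oxalyl chloride, ClC(=O)C(=O)Cl; N-hydroxyphthalimide, O=C1c2ccccc2C(=O)N1O
Why: The tertiary alcohol is converted to a redox-active oxalate, a precursor of the tertiary C10 radical.

**Step 19**
Reactants: 20
Product: 21, spiro-δ-lactone with C12 ketone (C9–C10 bond formed)
Conditions: [Ru(bpy)3](PF6)2 (2 mol%), Hantzsch ester, i-Pr2NEt, CH2Cl2 (0.005 M), blue LEDs, 25 °C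
Reagents that add atoms: none (adds H)
Why: Photoredox fragmentation of the oxalate (loss of 2 CO2 and phthalimide) gives the tertiary C10 radical, which cyclizes 6-exo onto C9 of the enone. Attack is axial, anti to the C8–C15 bond and syn to the C7 tether, giving the cis-fused lactone. The axial C19 shields the α-face of the A-ring radical, so C20 ends up axial. The C11 α-keto radical is reduced.

**Step 20**
Reactants: 21
Product: 22, C12 secondary alcohol
Conditions: NaBH4, MeOH/CH2Cl2, −20 °C
Reagents that add atoms: none (adds H)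
Why: The unhindered C12 ketone is the only ketone present, and the lactone, acetal and alkene are inert at −20 °C. The C12 stereochemistry is irrelevant.

**Step 21**
Reactants: 22
Product: 23, C12 imidazolyl thiocarbonate
Conditions: TCDI, DMAP, CH2Cl2, 40 °C
Reagents that add atoms: 1,1′-thiocarbonyldiimidazole, S=C(n1ccnc1)n1ccnc1
Why: Barton–McCombie activation of the secondary alcohol.

**Step 22**
Reactants: 23
Product: 24, deoxygenated lactone (C12 = CH2)
Conditions: Bu3SnH, AIBN, PhMe, 110 °C
Reagents that add atoms: none (adds H)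
Why: Radical deoxygenation removes the C12 oxygen and leaves the exocyclic alkene untouched.

**Step 23**
Reactants: 24
Product: 25, C15 allylic alcohol (epimeric)
Conditions: SeO2 (30 mol%), t-BuOOH, CH2Cl2, 25 °C
Reagents that add atoms: t-BuOOH, CC(C)(C)OO (source of the OH oxygen); SeO2, O=[Se]=O
Why: Riley/ene allylic oxidation at C15 of the exocyclic methylene, the classic kauranoid 15-oxidation.

**Step 24**
Reactants: 25
Product: 26, 15-oxo-16-ene (exocyclic enone)
Conditions: Dess–Martin periodinane, NaHCO3, CH2Cl2, 25 °C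
Reagents that add atoms: none
Why: Buffered oxidation of the secondary allylic alcohol (both epimers converge) to the enone.

**Step 25**
Reactants: 26
Product: 27, ludongnin H
Conditions: ene-reductase (OYE family), NADP+ (cat.), glucose/GDH, KPi pH 7.0, 10% DMSO, 30 °C
Reagents that add atoms: none (adds H2)
Why: Enzymatic hydride delivery to C17 and protonation at C16 reduce the exocyclic enone under neutral conditions, leaving the acetal and lactone intact. Any endo-methyl epimer at C16 (α to C15 ketone) is equilibrated to the exo-methyl ketone with DBU.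

---

**Compound list**

| # | Name | SMILES | Role |
|---|---|---|---|
| 1 | 3-ethoxycyclohex-2-en-1-one | CCOC1=CC(=O)CCC1 | starting material |
| 2 | 3-(hydroxymethyl)cyclohex-2-en-1-one | OCC1=CC(=O)CCC1 | intermediate |
| 3 | 3-(TBS-oxymethyl)cyclohex-2-en-1-one | CC(C)(C)[Si](C)(C)OCC1=CC(=O)CCC1 | intermediate |
| 4 | TMS enol ether of 3-methyl-3-(TBS-oxymethyl)cyclohexanone (C4 as drawn) | C[Si](C)(C)OC1=C[C@](C)(CO[Si](C)(C)C(C)(C)C)CCC1 | intermediate |
| 5 | 2-(dimethoxymethyl)-3-methyl-3-(TBS-oxymethyl)cyclohexanone (C5 epimers) | COC(OC)C1C(=O)CCC[C@@]1(C)CO[Si](C)(C)C(C)(C)C | intermediate |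
| 6 | cis-fused 2-methoxy-THF/cyclohexanone (C6 acetal, C10 ketone) | CO[C@H]1OC[C@]2(C)CCCC(=O)[C@H]12 | intermediate |
| 7 | exocyclic methylene analogue of 6 | CO[C@H]1OC[C@]2(C)CCCC(=C)[C@H]12 | intermediate |
| 8 | C10-hydroxy, C20-hydroxymethyl diol (C10 epimers) | CO[C@H]1OC[C@]2(C)CCCC(O)(CO)[C@H]12 | intermediate |
| 9 | 4-oxocyclohexane-1-carboxylic acid | OC(=O)C1CCC(=O)CC1 | starting material |
| 10 | tert-butyl 4-oxocyclohexane-1-carboxylate | CC(C)(C)OC(=O)C1CCC(=O)CC1 | intermediate |
| 11 | tert-butyl 1,4-dioxaspiro[4.5]decane-8-carboxylate | CC(C)(C)OC(=O)C1CCC2(CC1)OCCO2 | intermediate |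
| 12 | tert-butyl 8-allyl-1,4-dioxaspiro[4.5]decane-8-carboxylate | CC(C)(C)OC(=O)C1(CC=C)CCC2(CC1)OCCO2 | intermediate |
| 13 | tert-butyl 1-allyl-4-oxocyclohexane-1-carboxylate | CC(C)(C)OC(=O)C1(CC=C)CCC(=O)CC1 | intermediate |
| 14 | tert-butyl 1-allyl-4-oxocyclohexa-2,5-diene-1-carboxylate | CC(C)(C)OC(=O)C1(CC=C)C=CC(=O)C=C1 | intermediate |
| 15 | tert-butyl (R)-1-allyl-4-oxocyclohex-2-ene-1-carboxylate | CC(C)(C)OC(=O)[C@]1(CC=C)C=CC(=O)CC1 | intermediate |
| 16 | silyl dienol ether of 15 | CC(C)(C)OC(=O)[C@]1(CC=C)C=CC(O[Si](C)(C)C)=CC1 | intermediate |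
| 17 | tert-butyl 6-methylidene-4-oxobicyclo[3.2.1]oct-2-ene-1-carboxylate | CC(C)(C)OC(=O)[C@]12C=CC(=O)[C@H](C1)C(=C)C2 | intermediate |
| 18 | 6-methylidene-4-oxobicyclo[3.2.1]oct-2-ene-1-carboxylic acid | OC(=O)[C@]12C=CC(=O)[C@H](C1)C(=C)C2 | intermediate |
| 19 | C20 ester of 8 with 18 | CO[C@H]1OC[C@]2(C)CCCC(O)(COC(=O)[C@]34C=CC(=O)[C@H](C3)C(=C)C4)[C@H]12 | intermediate |
| 20 | tertiary N-phthalimidoyl oxalate of 19 | CO[C@H]1OC[C@]2(C)CCCC(OC(=O)C(=O)ON3C(=O)c4ccccc4C3=O)(COC(=O)[C@]56C=CC(=O)[C@H](C5)C(=C)C6)[C@H]12 | intermediate |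
| 21 | spirolactone, C12 ketone, C16=C17 | CO[C@H]1OC[C@]2(C)CCC[C@]3(COC(=O)[C@@]45C[C@@H](C(=O)C[C@H]43)C(=C)C5)[C@H]12 | intermediate |
| 22 | C12 alcohol | CO[C@H]1OC[C@]2(C)CCC[C@]3(COC(=O)[C@@]45C[C@@H](C(O)C[C@H]43)C(=C)C5)[C@H]12 | intermediate |
| 23 | C12 imidazolyl thiocarbonate | CO[C@H]1OC[C@]2(C)CCC[C@]3(COC(=O)[C@@]45C[C@@H](C(OC(=S)n6ccnc6)C[C@H]43)C(=C)C5)[C@H]12 | intermediate |
| 24 | C12-deoxy lactone | CO[C@H]1OC[C@]2(C)CCC[C@]3(COC(=O)[C@@]45C[C@@H](CC[C@H]43)C(=C)C5)[C@H]12 | intermediate |
| 25 | C15 allylic alcohol (epimers) | CO[C@H]1OC[C@]2(C)CCC[C@]3(COC(=O)[C@@]45C[C@@H](CC[C@H]43)C(=C)C5O)[C@H]12 | intermediate |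
| 26 | 15-oxo-16-ene (exocyclic enone) | CO[C@H]1OC[C@]2(C)CCC[C@]3(COC(=O)[C@@]45C[C@@H](CC[C@H]43)C(=C)C5=O)[C@H]12 | intermediate |
| 27 | ludongnin H | CO[C@H]1OC[C@]2(C)CCC[C@]3(COC(=O)[C@@]45C[C@@H](CC[C@H]43)[C@H](C)C5=O)[C@H]12 | target |

---

**Totals**
- Total steps: 25.
- Longest linear sequence: 18 steps (9 → 10 → … → 18 in steps 8–16, then steps 17–25).

**Three steps most likely to fail, with fallbacks**
1. **Step 15 (Pd cycloalkenylation).** The dienol ether may undergo Saegusa-type dehydrogenation back to the dienone instead of cyclizing.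
   *Fallback:* brominate the α′ position of enone 15, do a Bu3SnH- or (TMS)3SiH-mediated 5-exo radical cyclization onto the allyl group with PhSeSePh trapping of the primary radical, then oxidize and eliminate the selenide to install C16=C17.
2. **Step 19 (hindered 6-exo radical cyclization forming the C9–C10 vicinal quaternary/tertiary centres).** The ester must adopt the strained E-conformer, and premature reduction of the radical competes.
   *Fallback:* make the C9–C10 bond intermolecularly. Convert ketone 6 to the spiro-epoxide (Corey–Chaykovsky), open it with Cp2TiCl to give the C10 radical, add it to the methyl ester of acid 18, and close the δ-lactone afterwards by acid-mediated lactonization (C20–OH onto C7).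
3. **Step 13 (ene-reductase desymmetrization of 14).** The enzyme may not accept the bulky tert-butyl ester/allyl dienone, or may give low ee.
   *Fallback:* replace the enzyme with a catalytic asymmetric metal-hydride route, a chiral bisphosphine–CuH desymmetrizing 1,4-reduction of 14. If the ee is still inadequate, install C8 by enantioselective Pd-catalysed allylation of the corresponding cyclohexanone carboxylate instead.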